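**Loss rate.** Fraction per minute is the unit I work in for this flask.

| flask | left-handed substrate | right-handed substrate | solid reagent | remark | time |
|---|---|---|---|---|---|
| east | 0.34 mM | 0.34 mM | 1 mM | run made earlier |  |
| north-west | 0.75 mM | 0.75 mM | 1 mM | run made earlier |  |
| north-east | 0.50 mM | 0.50 mM | 0.50 mM | run made earlier |  |
| flask | 0.50 mM | 0.50 mM | 1.00 mM |  | 4.0 min |

- east (time / min: left-handed product / %, left-handed substrate / %): 0.500: 2.5, 48.9; 1.00: 2.7, 45.7; 1.33: 3.0, 45.4; 2.00: 6.0, 44.1; 2.50: 5.9, 42.7; 3.00: 7.9, 41.3
- north-west (time / min: left-handed product / %, left-handed substrate / %): 0.250: 1.1, 48.8; 0.417: 1.2, 49.3; 0.667: 1.5, 48.4; 0.833: 1.1, 47.5; 1.33: 3.0, 45.5; 2.00: 5.2, 44.6; 3.00: 7.1, 41.3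
- north-east (time / min: left-handed product / %, left-handed substrate / %): 0.667: 2.5, 48.1; 1.33: 3.3, 46.2; 2.00: 5.1, 43.3; 2.50: 6.0, 42.4; 3.00: 7.8, 41.1

(each reading ± 0.5 percentage points)

- partner is single-handed; left-handed substrate and right-handed substrate are mirror images of each other, charged as a racemate, each of them at the stated concentration
- solid, in amounts per volume of the solution: solid reagent
- steps thought possible: partner + left-handed substrate -> left-handed product; partner + right-handed substrate -> right-handed product; solid reagent <-> partner; left-handed product <-> right-handed product; partner <-> dormant form
- at the start none of the solid reagent is in solution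
- the handed part of partner does not stay in what it makes, so the products of the two hands are mirror images too

- the left-handed product standing at 4.0 min, as a percentage of the left-handed substrate and right-handed substrate together charged
- the change that raises the amount of left-handed product at 4.0 min, in percent of the left-handed substrate and right-handed substrate together charged most ("none" if none brings more than 2 percentage points) (epsilon / theta / none)
- amount of left-handed product at 4.0 min, in percent of the left-handed substrate and right-handed substrate together charged, after theta

- epsilon: doubling the dissolution coefficient of the solid reagent, all else as stated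
- theta: doubling the solubility of the solid reagent, all else as stated

The earlier runs differ in their charges, yet at 3.00 min their left-handed substrate reads 41.3%, 41.3% and 41.1%, from a start of half of the charge. I therefore use one loss rate, the pseudo-first-order constant: the fraction of the left-handed substrate that goes per minute, 0.0643 min⁻¹.

**Two ways.** If everything lost stood as left-handed product, the flask at 4.0 min would hold 11.3%. The product readings at 3.00 min average 7.60%, and a straight line from them gives 10.1%. The two ways part by 1.2 percentage points, with a scatter of 0.5 points on a reading.

**Which cheats.** The substrate way does: at 3.00 min the readings show 8.77% lost, more than the product found, and left-handed product may turn into right-handed product. Taking that share, 86.7%, I commit to 9.82%. The north-west run reads 1.1% of left-handed product at 0.250 min, more than the straight line gives there, so I see no lag and expect little from epsilon. Under theta I assume that the loss rate follows the solubility and take twice the loss rate, which gives 17.4%. That is 7.6 points above my figure, more than the mark of 2 points, so my choice is theta.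

**The forecast.** It gives 10.1%, theta and 18.2%, holding that “Dissolution is therefore fast and partner sits at its solubility limit”. Its figures stand above mine, and its choice is the same as mine.

**The result.** The flask gives 8.93%. Theta adds 6.9 points and reaches 15.9%, while epsilon adds 0.26 points, so theta is the change to make, as forecast.

    partner + left-handed substrate → left-handed product (k = 25.2 M⁻¹ s⁻¹)
    partner + right-handed substrate → right-handed product (k = 6.83 M⁻¹ s⁻¹)
    solid reagent ⇌ partner, rate k3*(cs3 - [partner]) while solid is left; crystals form when [partner] > cs3 (solubility = 0.0460 mM, k = 0.389 s⁻¹)
    left-handed product ⇌ right-handed product (k = 0.00471 s⁻¹)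
    partner ⇌ dormant form (K = 3.08, k = 0.0163 s⁻¹)

**Not at rest.** The loss rate puts left-handed substrate in this flask at 38.7% at 4.0 min, and it stands at 38.6%, with 77% of its own charge remaining. The flask has not come to rest. At ten times the time, 40.0 min, left-handed product stands at 36.2% and right-handed product at 36.6%. The loss rate gives 3.82% of left-handed substrate there, and the flask holds 3.28%. Right-handed substrate still stands at 23.9%, and solid reagent at 8.55% of its charge.

**Second flask.** For the same flask read at 10 min, the loss rate gives 26.3% of left-handed substrate. That neighbour holds 25.8%, with 17.3% of left-handed product.

(The runs stem from a simulated flask for substances that don't exist; the scatter is artificial.)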